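## Structural features

Scaposin is a flavone: benzene ring A is fused to 4-pyranone ring C (a chromen-4-one), and aryl ring B is attached to C2 of ring C through the C2–C1' bond. Ring A is fully substituted, with O1 on C8a, the carbonyl carbon C4 on C4a, hydroxyls on C5 and C7 and methoxy groups on C6 and C8. Ring B carries a hydroxyl on C3' and methoxy groups on C4' and C5'. The molecule is flat and has no stereocentre, so no configuration has to be set or preserved. The fragile elements are the three phenols on oxygen-rich rings, which are easily oxidised to quinones, and the pyranone, which opens in hot hydroxide. In acid, ring C can also open and reclose with exchange of C6 and C8 (Wessely–Moser); this is harmless only because both positions end as methoxy-bearing carbons. The real difficulty is not the skeleton but the sorting of seven oxygens into three hydroxyls and four methyl ethers, above all the alternating OH/OMe/OH/OMe array on ring A. The key step uses the fact that C8a and C4a are adjacent ring A carbons bearing O1 and C4, which are the two carbons of an aryne; the C5 oxygen beside C4a tells its two ends apart while C8 stays C–H.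

## Logic of the disconnections

20 to 19: the benzylic C–O bond on O3' is cut. Ring B then travels through all earlier steps as a triether that resists organolithium, fluoride, acid, NBS and methoxide. The forward step must remove benzyl without reducing C2=C3, which is helped by the absence of any halogen at that point.

19 to 18 to 17: the C8–OMe bond and then the C8–Br bond are cut. In 17, C8 is the only C–H of ring A and lies ortho to the C7 hydroxyl and para to the C5 hydroxyl, so the last oxygen enters at a position that cannot be mistaken. Taking this oxygen out is also what makes the two ends of 14 different. The forward steps require NBS to prefer ring A of 17 over ring B and C3, and the copper-mediated substitution on 18 to outrun reductive loss of bromine.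

17 to 16: the two O–CH2OMe bonds on O5 and O7 are cut. These oxygens need a small, inductively withdrawing group that survives nBuLi, fluoride and 125 °C and leaves in dilute acid while the benzyl ether stays.

16 to 8 and 13: C8a–O1, C4a–C4 and O1–C2 are cut. Ring C disappears and the molecule falls into two benzene derivatives of similar size. The forward step demands that the carboxylate oxygen of 13 attacks the C8a end of 14 and that the resulting phenoxide closes in the 6-endo mode.

8 to 5 to 4: the C–Si and O–S bonds are cut, then the C–Br bond. 4 has a mirror plane, so its two ortho positions are the same and bromination poses no regiochemical question. The bromine then serves to carry silicon from oxygen to carbon.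

4 to 2 to 1: the aryl C–O bond para to the methoxy group is cut back to C–H, then the two MOM groups are removed. In 2 that C–H is the only one without an ortho substituent, which is the selectivity rule of iridium-catalysed borylation. 1 already holds the future C6 methoxy group between the two oxygens that become O5 and O7.

13 to 11 to 10 to 9: the bond between the alkyne and the carboxyl carbon is cut (CO2), then the alkyne is traced to the aldehyde carbon plus one carbon, then the benzyl group is removed. Each forward step is a standard operation on an electron-rich benzaldehyde.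

## Other disconnections considered

Alternative 1: The cut is at both ring A methoxy C–O bonds (C6–O and C8–O). In the forward direction 2-[3-(benzyloxy)-4,5-dimethoxyphenyl]-5,7-dihydroxy-4H-chromen-4-one A1 would be dibrominated to the 6,8-dibromide A2, which NaOMe and CuBr in hot DMF/MeOH would convert into 3'-O-benzylscaposin A3 (the same compound as 19).
- In favour: A1 should be available in a few classical steps from a commercial acylphloroglucinol and 10, and exhaustive bromination of ring A has no regiochemical question. No aryne precursor or sealed tube is needed. On step economy this alternative is the better plan.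
- Against: two Ullmann-type substitutions must go to completion on one doubly deprotonated ring. Each C–Br bond could be reduced instead, which would give mono-methoxy and debrominated flavones of very similar polarity. Two equivalents of NBS also raise the risk of attack on ring B.
- Comparison: on structure the two plans meet at the same compound, but the chosen plan brings the C6 methoxy group in from 1 and needs the copper step only once. On mechanism they are equal, since step 11 is the same reaction type.

Alternative 2: The cut is at C8–C8a, with C4a–C5 made beforehand. A C5-metalated pyranone from 2-[3-(benzyloxy)-4,5-dimethoxyphenyl]-5-bromo-4H-pyran-4-one A5 would add to the mixed squarate 3-methoxy-4-(propan-2-yloxy)cyclobut-3-ene-1,2-dione A4 to give hydroxycyclobutenone A6. Heating A6 in xylene would open the four-membered ring (4π) to a dienylketene, which would close onto the pyranone double bond (6π) and tautomerise to hydroquinone A7.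
- In favour: all four ring A oxygens come from A4, so no halogenation or copper step is needed; on the placement of the C8 oxygen this alternative is the better one. The key step needs no reagent, and the chelated C5 hydroxyl of A7 should allow selective methylation at O8.
- Against: the organometallic must choose one of two carbonyls of A4 that differ only by OMe against OiPr, so C6/C7 regiochemistry is weakly controlled. Metalated 4-pyranones are prone to ring opening, A7 is an air-sensitive hydroquinone, and the isopropyl ether must later be cleaved beside several methyl ethers.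
- Comparison: on mechanism the pericyclic cascade is well behaved with aryl and alkenyl groups, but a pyranone as the 2π partner is less secure than the polar aryne cascade. Step economy is about equal, with fewer steps after the key step and more before it.

Alternative 3: The cut is at O1–C8a. Constant-current oxidation of diketone A8 at graphite in (CF3)2CHOH with Bu4NBF4 would join the enol oxygen to the only free ring A carbon, removing two electrons and two protons, to give 5,7,3'-tri-O-benzylscaposin A9.
- In favour: no leaving group is needed at C8a, the ring A C–H is unique, and A8 comes from a plain Claisen condensation. One hydrogenolysis of A9 would finish the synthesis, so the endgame is better than in the chosen plan.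
- Against: A8 holds two very electron-rich rings and three benzyl ethers with oxidation potentials near that of the enol. Over-oxidation to quinones, loss of alkyl groups from radical cations and C–C coupling through the central carbon could all compete. The ring A half of A8 is a pentaoxygenated benzene with two kinds of ether and needs a synthesis at least as long as that of 8.
- Comparison: on structure the plans are equal, each resting on a single ring A C–H. On mechanism the chosen plan follows a known regiochemical rule, whereas the chemoselectivity of radical-cation chemistry on this substrate is hard to predict. Overall step economy is probably equal.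

Key step: step 8

Remark on the chemistry (assumption): 1 and 9 are treated as catalogue compounds and flavone numbering is used for ring positions. Mapping 8, 13 and 16 atom by atom onto 20 showed no structural error, so only the access to 8 was redesigned: phenol 4 is reached in two steps by C–H borylation and oxidation.

## Route

Step 1
Reactants: 1 2-methoxybenzene-1,3-diol (2-methoxyresorcinol)
Product: 2 2-methoxy-1,3-bis(methoxymethoxy)benzene
Conditions: MOMCl, iPr2NEt, CH2Cl2, 0 °C → rt
Reagents that add atoms: chloromethyl methyl ether, COCCl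
Why: O-alkylation of two equivalent phenols (MOM protection); MOM withstands nBuLi, fluoride and 125 °C and later polarises the aryne through its inductive effect.

Step 2
Reactants: 2 2-methoxy-1,3-bis(methoxymethoxy)benzene
Product: 4 4-methoxy-3,5-bis(methoxymethoxy)phenol, via pinacol boronate 3 (not isolated)
Conditions: B2pin2, [Ir(OMe)(cod)]2 (cat.), dtbpy (cat.), THF, 80 °C; then NaOH, H2O2, THF/H2O, 0 °C
Reagents that add atoms: bis(pinacolato)diboron, CC1(C)OB(OC1(C)C)B1OC(C)(C)C(C)(C)O1 (boryl group of 3 only); hydrogen peroxide, OO (phenol oxygen of 4)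
Why: Iridium-catalysed aromatic C–H borylation is sterically controlled and should take the only C–H with no ortho substituent, para to the methoxy group; alkaline peroxide then converts C–B into C–OH by 1,2-migration of the aryl group from boron to oxygen without harming the MOM acetals.

Step 3
Reactants: 4 4-methoxy-3,5-bis(methoxymethoxy)phenol
Product: 5 2-bromo-4-methoxy-3,5-bis(methoxymethoxy)phenol
Conditions: NBS (1.0 equiv), CH2Cl2, −78 → 0 °C
Reagents that add atoms: N-bromosuccinimide, O=C1CCC(=O)N1Br
Why: Electrophilic aromatic bromination ortho to the phenol; the para position is blocked and the two ortho positions are equivalent, so one equivalent at low temperature should give the monobromide under neutral conditions that spare the acetals.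

Step 4
Reactants: 5 2-bromo-4-methoxy-3,5-bis(methoxymethoxy)phenol
Product: 8 4-methoxy-3,5-bis(methoxymethoxy)-2-(trimethylsilyl)phenyl trifluoromethanesulfonate, via aryl silyl ether 6 (not isolated), via lithium silylphenoxide 7 (not isolated)
Conditions: HMDS, THF, 65 °C, concentrate; nBuLi, THF, −78 °C; Tf2O, −78 → 0 °C
Reagents that add atoms: hexamethyldisilazane, C[Si](C)(C)N[Si](C)(C)C; n-butyllithium, [Li]CCCC (lithium of 7 only); trifluoromethanesulfonic anhydride, O=S(=O)(OS(=O)(=O)C(F)(F)F)C(F)(F)F
Why: O-silylation, bromine–lithium exchange and 1,3-migration of silicon from oxygen to carbon (retro-Brook rearrangement, driven by phenoxide formation), then O-triflation; this is the standard sequence to ortho-silylaryl triflates (Kobayashi aryne precursors).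

Step 5
Reactants: 9 3-hydroxy-4,5-dimethoxybenzaldehyde
Product: 10 3-(benzyloxy)-4,5-dimethoxybenzaldehyde
Conditions: BnBr, K2CO3, DMF, rt
Reagents that add atoms: benzyl bromide, BrCc1ccccc1
Why: Williamson ether synthesis on the only phenol; benzyl survives every later step and is removed last under neutral conditions.

Step 6
Reactants: 10 3-(benzyloxy)-4,5-dimethoxybenzaldehyde
Product: 11 1-(benzyloxy)-5-(2,2-dibromoethenyl)-2,3-dimethoxybenzene
Conditions: CBr4, PPh3, Zn, CH2Cl2, 0 °C → rt
Reagents that add atoms: carbon tetrabromide, BrC(Br)(Br)Br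
Why: Corey–Fuchs dibromo-olefination, a Wittig reaction of Ph3P=CBr2 generated with zinc, adds the one carbon needed for the alkyne.

Step 7
Reactants: 11 1-(benzyloxy)-5-(2,2-dibromoethenyl)-2,3-dimethoxybenzene
Product: 13 3-[3-(benzyloxy)-4,5-dimethoxyphenyl]prop-2-ynoic acid, via lithium acetylide 12 (not isolated)
Conditions: nBuLi (2.2 equiv), THF, −78 °C; CO2, −78 °C → rt; aq. HCl
Reagents that add atoms: n-butyllithium, [Li]CCCC (lithium of 12 only); carbon dioxide, O=C=O
Why: Second stage of the Corey–Fuchs sequence: bromine–lithium exchange, α-elimination and 1,2-hydrogen shift (Fritsch–Buttenberg–Wiechell rearrangement) give the alkyne, the second equivalent of nBuLi deprotonates it, and the acetylide is carboxylated by CO2.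

Step 8
Reactants: 8 4-methoxy-3,5-bis(methoxymethoxy)-2-(trimethylsilyl)phenyl trifluoromethanesulfonate; 13 3-[3-(benzyloxy)-4,5-dimethoxyphenyl]prop-2-ynoic acid
Product: 16 2-[3-(benzyloxy)-4,5-dimethoxyphenyl]-6-methoxy-5,7-bis(methoxymethoxy)-4H-chromen-4-one, via aryne 14 (not isolated), via cesium acylphenoxide 15 (not isolated)
Conditions: CsF (4 equiv), THF, 125 °C, sealed tube
Reagents that add atoms: cesium fluoride, [Cs+].[F-] (cesium counter-ion of 15 only)
Why: Fluoride attacks silicon of 8 and triflate leaves, giving aryne 14 (C4a≡C8a); the cesium carboxylate of 13 adds through oxygen to C8a, the aryl anion formed at C4a attacks the ester carbonyl (4-exo-trig) and the four-membered alkoxide opens to acylphenoxide 15, a net insertion of the aryne into the acid C–O bond. The phenoxide oxygen then adds to the β-carbon of the ynone (oxa-Michael addition) and C3 is protonated by the proton of the original acid, giving 16; ring C is the only ring retained and it closes in the 6-endo-dig mode. The closest known reaction type is the fluoride-induced insertion of arynes into the C–O bond of carboxylic acids to give ortho-hydroxyaryl ketones, which with arylpropiolic acids runs on to flavones; only this trioxygenated aryne is new. No stereocentre is formed. The step needs the oxygen nucleophile to enter at C8a and not at C4a: the C5 OMOM group next to C4a distorts and polarises the aryne so that attack occurs at the remote carbon and the negative charge develops beside the inductively withdrawing oxygen, while the C8 side is an unhindered C–H. It also needs acylation of the aryl anion to outrun its protonation, which the aprotic medium, the high temperature and the largely deprotonated acid should favour, and 6-endo closure to be preferred over 5-exo closure, which the polarised ynone and the stability of the pyranone should secure. MOM and benzyl ethers are inert to CsF at 125 °C.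

Step 9
Reactants: 16 2-[3-(benzyloxy)-4,5-dimethoxyphenyl]-6-methoxy-5,7-bis(methoxymethoxy)-4H-chromen-4-one
Product: 17 2-[3-(benzyloxy)-4,5-dimethoxyphenyl]-5,7-dihydroxy-6-methoxy-4H-chromen-4-one
Conditions: 3 M HCl, MeOH/THF, 50 °C
Reagents that add atoms: none
Why: Acid-catalysed acetal cleavage removes both MOM groups while benzyl and methyl ethers and the pyranone are stable; an acid-induced C6/C8 exchange (Wessely–Moser) would be harmless, since brominating and methoxylating the remaining ring A C–H of either isomer leads to the same 19.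

Step 10
Reactants: 17 2-[3-(benzyloxy)-4,5-dimethoxyphenyl]-5,7-dihydroxy-6-methoxy-4H-chromen-4-one
Product: 18 2-[3-(benzyloxy)-4,5-dimethoxyphenyl]-8-bromo-5,7-dihydroxy-6-methoxy-4H-chromen-4-one
Conditions: NBS (1.0 equiv), DMF, 0 °C
Reagents that add atoms: N-bromosuccinimide, O=C1CCC(=O)N1Br
Why: Electrophilic aromatic bromination; C8 is the only ring A C–H and is ortho to the free C7 hydroxyl and para to the C5 hydroxyl, so this ring should react much faster than the fully etherified ring B on the electron-poor C2 or than C3.

Step 11
Reactants: 18 2-[3-(benzyloxy)-4,5-dimethoxyphenyl]-8-bromo-5,7-dihydroxy-6-methoxy-4H-chromen-4-one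
Product: 19 2-[3-(benzyloxy)-4,5-dimethoxyphenyl]-5,7-dihydroxy-6,8-dimethoxy-4H-chromen-4-one (3'-O-benzylscaposin)
Conditions: NaOMe (excess), CuBr, DMF/MeOH, 110 °C; aq. HCl work-up
Reagents that add atoms: sodium methoxide, [Na+].[O-]C
Why: Copper-mediated Ullmann-type methoxylation of an aryl bromide through a monovalent copper methoxide; the reaction type is established for 6- and 8-halo-5,7-dihydroxyflavones, whose phenoxides are tolerated, and the benzyl ether is inert to methoxide.

Step 12
Reactants: 19 2-[3-(benzyloxy)-4,5-dimethoxyphenyl]-5,7-dihydroxy-6,8-dimethoxy-4H-chromen-4-one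
Product: 20 scaposin, 5,7-dihydroxy-2-(3-hydroxy-4,5-dimethoxyphenyl)-6,8-dimethoxy-4H-chromen-4-one
Conditions: H2 (1 atm), Pd/C, EtOAc/MeOH, rt
Reagents that add atoms: none
Why: Catalytic hydrogenolysis of the aryl benzyl ether; at 1 atm and room temperature the C2=C3 bond, conjugated with the carbonyl and two aryl rings, should remain, and no other reducible group is present.

## Compound list

1 | 2-methoxybenzene-1,3-diol (2-methoxyresorcinol) | COc1c(O)cccc1O | starting material
2 | 2-methoxy-1,3-bis(methoxymethoxy)benzene | COCOc1cccc(OCOC)c1OC | intermediate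
3 | 2-[4-methoxy-3,5-bis(methoxymethoxy)phenyl]-4,4,5,5-tetramethyl-1,3,2-dioxaborolane | COCOc1cc(B2OC(C)(C)C(C)(C)O2)cc(OCOC)c1OC | intermediate (not isolated)
4 | 4-methoxy-3,5-bis(methoxymethoxy)phenol | COCOc1cc(O)cc(OCOC)c1OC | intermediate
5 | 2-bromo-4-methoxy-3,5-bis(methoxymethoxy)phenol | COCOc1cc(O)c(Br)c(OCOC)c1OC | intermediate
6 | [2-bromo-4-methoxy-3,5-bis(methoxymethoxy)phenoxy](trimethyl)silane | COCOc1cc(O[Si](C)(C)C)c(Br)c(OCOC)c1OC | intermediate (not isolated)
7 | lithium 4-methoxy-3,5-bis(methoxymethoxy)-2-(trimethylsilyl)phenolate | [Li+].[O-]c1cc(OCOC)c(OC)c(OCOC)c1[Si](C)(C)C | intermediate (not isolated)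
8 | 4-methoxy-3,5-bis(methoxymethoxy)-2-(trimethylsilyl)phenyl trifluoromethanesulfonate | C[Si](C)(C)c1c(OCOC)c(OC)c(OCOC)cc1OS(=O)(=O)C(F)(F)F | intermediate
9 | 3-hydroxy-4,5-dimethoxybenzaldehyde | COc1cc(C=O)cc(O)c1OC | starting material
10 | 3-(benzyloxy)-4,5-dimethoxybenzaldehyde | COc1cc(C=O)cc(OCc2ccccc2)c1OC | intermediate
11 | 1-(benzyloxy)-5-(2,2-dibromoethenyl)-2,3-dimethoxybenzene | COc1cc(C=C(Br)Br)cc(OCc2ccccc2)c1OC | intermediate
12 | lithium [3-(benzyloxy)-4,5-dimethoxyphenyl]ethynide | [Li+].[C-]#Cc1cc(OC)c(OC)c(OCc2ccccc2)c1 | intermediate (not isolated)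
13 | 3-[3-(benzyloxy)-4,5-dimethoxyphenyl]prop-2-ynoic acid | OC(=O)C#Cc1cc(OCc2ccccc2)c(OC)c(OC)c1 | intermediate
14 | 4-methoxy-3,5-bis(methoxymethoxy)benzyne (1,2-didehydro-4-methoxy-3,5-bis(methoxymethoxy)benzene) | COCOC1=CC#CC(OCOC)=C1OC | intermediate (not isolated)
15 | cesium 2-{3-[3-(benzyloxy)-4,5-dimethoxyphenyl]prop-2-ynoyl}-4-methoxy-3,5-bis(methoxymethoxy)phenolate | [Cs+].[O-]c1cc(OCOC)c(OC)c(OCOC)c1C(=O)C#Cc1cc(OC)c(OC)c(OCc2ccccc2)c1 | intermediate (not isolated)
16 | 2-[3-(benzyloxy)-4,5-dimethoxyphenyl]-6-methoxy-5,7-bis(methoxymethoxy)-4H-chromen-4-one | COCOc1cc2oc(-c3cc(OC)c(OC)c(OCc4ccccc4)c3)cc(=O)c2c(OCOC)c1OC | intermediate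
17 | 2-[3-(benzyloxy)-4,5-dimethoxyphenyl]-5,7-dihydroxy-6-methoxy-4H-chromen-4-one | COc1cc(-c2cc(=O)c3c(O)c(OC)c(O)cc3o2)cc(OCc2ccccc2)c1OC | intermediate
18 | 2-[3-(benzyloxy)-4,5-dimethoxyphenyl]-8-bromo-5,7-dihydroxy-6-methoxy-4H-chromen-4-one | COc1cc(-c2cc(=O)c3c(O)c(OC)c(O)c(Br)c3o2)cc(OCc2ccccc2)c1OC | intermediate
19 | 2-[3-(benzyloxy)-4,5-dimethoxyphenyl]-5,7-dihydroxy-6,8-dimethoxy-4H-chromen-4-one (3'-O-benzylscaposin) | COc1cc(-c2cc(=O)c3c(O)c(OC)c(O)c(OC)c3o2)cc(OCc2ccccc2)c1OC | intermediate
20 | scaposin, 5,7-dihydroxy-2-(3-hydroxy-4,5-dimethoxyphenyl)-6,8-dimethoxy-4H-chromen-4-one | COc1cc(-c2cc(=O)c3c(O)c(OC)c(O)c(OC)c3o2)cc(O)c1OC | target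

## Step count and risks

Total: 12 steps. Longest linear sequence: 9 steps (steps 1–4, then 8–12); the other branch (steps 5–7, then 8–12) has 8.

**Step 8 (key step).** The most likely failures are loss of regiocontrol in the addition to 14, because the C7 and C6 oxygens exert weak opposing effects; protonation of the aryl anion before acylation, which stops at an aryl ester; and decarboxylation of the cesium arylpropiolate at 125 °C.
Fallback (sets out from 11 and 5, returns at 16):
- 11 is converted as in step 7 into 12, which is quenched with N-methoxy-N-methylcarbamoyl chloride instead of CO2 to give 3-[3-(benzyloxy)-4,5-dimethoxyphenyl]-N-methoxy-N-methylprop-2-ynamide F1.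
- 5 is treated with nBuLi (2.2 equiv, THF, −78 °C; O–H deprotonation, then bromine–lithium exchange) and acylated with F1. Aqueous work-up gives 3-[3-(benzyloxy)-4,5-dimethoxyphenyl]-1-[2-hydroxy-5-methoxy-4,6-bis(methoxymethoxy)phenyl]prop-2-yn-1-one F2, the protonated form of 15.
- K2CO3 in acetone closes ring C by the same 6-endo-dig oxa-Michael addition to give 16.
The regiochemistry is then fixed by the position of bromine in 5 and no aryne is involved.

**Step 11.** Reductive loss of bromine may compete with C–O bond formation on the very electron-rich bis-phenoxide, and methoxide may open the pyranone at 110 °C.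
Fallback (sets out from 18, returns at 20):
- Both phenols of 18 are benzylated (BnBr, K2CO3, Bu4NI, DMF, 60 °C) to give 5,7-bis(benzyloxy)-2-[3-(benzyloxy)-4,5-dimethoxyphenyl]-8-bromo-6-methoxy-4H-chromen-4-one F3.
- Palladium-catalysed C–O coupling with methanol (Pd2(dba)3, tBuBrettPhos, Cs2CO3, MeOH/toluene, 80 °C; Buchwald–Hartwig etherification on zerovalent palladium) gives 5,7-bis(benzyloxy)-2-[3-(benzyloxy)-4,5-dimethoxyphenyl]-6,8-dimethoxy-4H-chromen-4-one F4.
- One hydrogenolysis (H2, Pd/C) removes all three benzyl groups and gives 20.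

**Step 10.** Bromination of ring B ortho or para to its ether oxygens, bromination at C3, or double bromination may compete.
Fallback (sets out from 17, returns at 20; avoids halogenation and step 11):
- Selective benzylation of the more acidic, non-chelated C7 hydroxyl (BnBr, 1.05 equiv, K2CO3, acetone, reflux) gives 7-(benzyloxy)-2-[3-(benzyloxy)-4,5-dimethoxyphenyl]-5-hydroxy-6-methoxy-4H-chromen-4-one F5.
- Elbs persulfate oxidation (K2S2O8, aq. NaOH/pyridine, rt) attacks para to the C5 phenoxide, which is C8, and gives potassium 7-(benzyloxy)-2-[3-(benzyloxy)-4,5-dimethoxyphenyl]-5-hydroxy-6-methoxy-4-oxo-4H-chromen-8-yl sulfate F6.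
- Warm aq. HCl with Na2SO3 hydrolyses F6 to 7-(benzyloxy)-2-[3-(benzyloxy)-4,5-dimethoxyphenyl]-5,8-dihydroxy-6-methoxy-4H-chromen-4-one F7.
- Me2SO4 (1 equiv), K2CO3, acetone under argon methylates the free C8 hydroxyl, the C5 hydroxyl being chelated, to give 7-(benzyloxy)-2-[3-(benzyloxy)-4,5-dimethoxyphenyl]-5-hydroxy-6,8-dimethoxy-4H-chromen-4-one F8.
- Hydrogenolysis (H2, Pd/C) gives 20.

**Step 4.** The silyl migration may be incomplete at a carbon crowded by two oxygen substituents, with the aryllithium being protonated or attacking a MOM group, and triflation of the hindered phenoxide may be slow.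
Fallback (sets out from 4, returns at 8; directed ortho-metalation in place of halogen–metal exchange):
- 4 is carbamoylated (Et2NCOCl, NaH, THF) to 4-methoxy-3,5-bis(methoxymethoxy)phenyl N,N-diethylcarbamate F9.
- sBuLi/TMEDA (THF, −78 °C) lithiates the C–H lying between the carbamate and an OMOM group, and TMSCl gives 4-methoxy-3,5-bis(methoxymethoxy)-2-(trimethylsilyl)phenyl N,N-diethylcarbamate F10.
- LiAlH4 (THF, 0 °C → rt) cleaves the carbamate to 4-methoxy-3,5-bis(methoxymethoxy)-2-(trimethylsilyl)phenol F11.
- nBuLi, then Tf2O (−78 °C) gives 8.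

## Further compounds

F1 | step 8 | 3-[3-(benzyloxy)-4,5-dimethoxyphenyl]-N-methoxy-N-methylprop-2-ynamide | CON(C)C(=O)C#Cc1cc(OC)c(OC)c(OCc2ccccc2)c1
F2 | step 8 | 3-[3-(benzyloxy)-4,5-dimethoxyphenyl]-1-[2-hydroxy-5-methoxy-4,6-bis(methoxymethoxy)phenyl]prop-2-yn-1-one | COCOc1cc(O)c(C(=O)C#Cc2cc(OC)c(OC)c(OCc3ccccc3)c2)c(OCOC)c1OC
F3 | step 11 | 5,7-bis(benzyloxy)-2-[3-(benzyloxy)-4,5-dimethoxyphenyl]-8-bromo-6-methoxy-4H-chromen-4-one | COc1cc(-c2cc(=O)c3c(OCc4ccccc4)c(OC)c(OCc4ccccc4)c(Br)c3o2)cc(OCc2ccccc2)c1OC
F4 | step 11 | 5,7-bis(benzyloxy)-2-[3-(benzyloxy)-4,5-dimethoxyphenyl]-6,8-dimethoxy-4H-chromen-4-one | COc1cc(-c2cc(=O)c3c(OCc4ccccc4)c(OC)c(OCc4ccccc4)c(OC)c3o2)cc(OCc2ccccc2)c1OC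
F5 | step 10 | 7-(benzyloxy)-2-[3-(benzyloxy)-4,5-dimethoxyphenyl]-5-hydroxy-6-methoxy-4H-chromen-4-one | COc1cc(-c2cc(=O)c3c(O)c(OC)c(OCc4ccccc4)cc3o2)cc(OCc2ccccc2)c1OC
F6 | step 10 | potassium 7-(benzyloxy)-2-[3-(benzyloxy)-4,5-dimethoxyphenyl]-5-hydroxy-6-methoxy-4-oxo-4H-chromen-8-yl sulfate | [K+].COc1cc(-c2cc(=O)c3c(O)c(OC)c(OCc4ccccc4)c(OS(=O)(=O)[O-])c3o2)cc(OCc2ccccc2)c1OC
F7 | step 10 | 7-(benzyloxy)-2-[3-(benzyloxy)-4,5-dimethoxyphenyl]-5,8-dihydroxy-6-methoxy-4H-chromen-4-one | COc1cc(-c2cc(=O)c3c(O)c(OC)c(OCc4ccccc4)c(O)c3o2)cc(OCc2ccccc2)c1OC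
F8 | step 10 | 7-(benzyloxy)-2-[3-(benzyloxy)-4,5-dimethoxyphenyl]-5-hydroxy-6,8-dimethoxy-4H-chromen-4-one | COc1cc(-c2cc(=O)c3c(O)c(OC)c(OCc4ccccc4)c(OC)c3o2)cc(OCc2ccccc2)c1OC
F9 | step 4 | 4-methoxy-3,5-bis(methoxymethoxy)phenyl N,N-diethylcarbamate | CCN(CC)C(=O)Oc1cc(OCOC)c(OC)c(OCOC)c1
F10 | step 4 | 4-methoxy-3,5-bis(methoxymethoxy)-2-(trimethylsilyl)phenyl N,N-diethylcarbamate | CCN(CC)C(=O)Oc1cc(OCOC)c(OC)c(OCOC)c1[Si](C)(C)C
F11 | step 4 | 4-methoxy-3,5-bis(methoxymethoxy)-2-(trimethylsilyl)phenol | COCOc1cc(O)c([Si](C)(C)C)c(OCOC)c1OC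
A1 | alternative 1 | 2-[3-(benzyloxy)-4,5-dimethoxyphenyl]-5,7-dihydroxy-4H-chromen-4-one | COc1cc(-c2cc(=O)c3c(O)cc(O)cc3o2)cc(OCc2ccccc2)c1OC
A2 | alternative 1 | 2-[3-(benzyloxy)-4,5-dimethoxyphenyl]-6,8-dibromo-5,7-dihydroxy-4H-chromen-4-one | COc1cc(-c2cc(=O)c3c(O)c(Br)c(O)c(Br)c3o2)cc(OCc2ccccc2)c1OC
A3 | alternative 1 | 3'-O-benzylscaposin, 2-[3-(benzyloxy)-4,5-dimethoxyphenyl]-5,7-dihydroxy-6,8-dimethoxy-4H-chromen-4-one | COc1cc(-c2cc(=O)c3c(O)c(OC)c(O)c(OC)c3o2)cc(OCc2ccccc2)c1OC
A4 | alternative 2 | 3-methoxy-4-(propan-2-yloxy)cyclobut-3-ene-1,2-dione | COC1=C(OC(C)C)C(=O)C1=O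
A5 | alternative 2 | 2-[3-(benzyloxy)-4,5-dimethoxyphenyl]-5-bromo-4H-pyran-4-one | COc1cc(-c2cc(=O)c(Br)co2)cc(OCc2ccccc2)c1OC
A6 | alternative 2 | 2-[3-(benzyloxy)-4,5-dimethoxyphenyl]-5-[1-hydroxy-2-methoxy-4-oxo-3-(propan-2-yloxy)cyclobut-2-en-1-yl]-4H-pyran-4-one | COC1=C(OC(C)C)C(=O)C1(O)c1coc(-c2cc(OC)c(OC)c(OCc3ccccc3)c2)cc1=O
A7 | alternative 2 | 2-[3-(benzyloxy)-4,5-dimethoxyphenyl]-5,8-dihydroxy-6-methoxy-7-(propan-2-yloxy)-4H-chromen-4-one | COc1cc(-c2cc(=O)c3c(O)c(OC)c(OC(C)C)c(O)c3o2)cc(OCc2ccccc2)c1OC
A8 | alternative 3 | 1-[2,4-bis(benzyloxy)-3,5-dimethoxyphenyl]-3-[3-(benzyloxy)-4,5-dimethoxyphenyl]propane-1,3-dione | COc1cc(C(=O)CC(=O)c2cc(OC)c(OCc3ccccc3)c(OC)c2OCc2ccccc2)cc(OCc2ccccc2)c1OC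
A9 | alternative 3 | 5,7,3'-tri-O-benzylscaposin, 5,7-bis(benzyloxy)-2-[3-(benzyloxy)-4,5-dimethoxyphenyl]-6,8-dimethoxy-4H-chromen-4-one | COc1cc(-c2cc(=O)c3c(OCc4ccccc4)c(OC)c(OCc4ccccc4)c(OC)c3o2)cc(OCc2ccccc2)c1OC
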